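## Retrosynthetic overview

1. The target comes from global fluoride removal of two aryl TBS ethers and a TMSE ester from the fully protected azaphilone ester.
2. Key step: a direct, enantioselective dearomative C7 acyloxylation of the 7-deoxy azaphilone with a preformed chiral bis(aroyloxy)-λ³-iodane. This sets the quaternary C7 carbinol centre and installs the bis-TBS orsellinate ester in one operation.
3. The 7-deoxy azaphilone comes from Ag(I) 6-endo cycloisomerisation of an o-alkynylbenzaldehyde, which closes the pyran ring.
4. That enynal comes from two Sonogashira couplings on an aryl iodide, which is made by Comins ortho-lithiation/iodination of a 2-methylresorcinol-derived aldehyde.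
5. Ring order: the arene (commercial), then the pyran, then dearomatisation to the bicyclic dienedione, which sets C7. The chiral iodoarene and the silylated orsellinic acid are made in two short side branches from commercial materials.

Assumptions: 2-iodoresorcinol, both enantiomers of ethyl lactate and orsellinic acid are commercial. The iodoarene is used as the enantiomer that delivers 7R.

## Route

**Step 1**
Reactants: **1** 2,4-dihydroxy-3-methylbenzaldehyde; **2** iodomethane
Product: **3** 2,4-dimethoxy-3-methylbenzaldehyde
Conditions: MeI (4 equiv), K2CO3 (4 equiv), DMF, 50 °C, 12 h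
Reagents that add atoms: MeI, CI (**2**)
Why: Williamson O-methylation of both phenols (DMF and mild heating are needed for the H-bonded 2-OH); no stereocentre is involved.

**Step 2**
Reactants: **3** 2,4-dimethoxy-3-methylbenzaldehyde; **4** iodine
Product: **5** 2-iodo-4,6-dimethoxy-5-methylbenzaldehyde
Conditions: (a) LiN(Me)CH2CH2NMe2 (from N,N,N′-trimethylethylenediamine and n-BuLi), THF, −20 °C; (b) n-BuLi, −20 °C, 12 h; (c) I2, −78 °C → rt; aqueous workup
Reagents that add atoms: I2, II (**4**)
Why: Comins in-situ α-amino-alkoxide directed ortho-lithiation goes to C6, the only free position ortho to the masked CHO, which places iodine meta to both oxygens, a site electrophilic iodination cannot reach.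

**Step 3**
Reactants: **5** 2-iodo-4,6-dimethoxy-5-methylbenzaldehyde
Product: **6** 2-iodo-4,6-dihydroxy-5-methylbenzaldehyde
Conditions: BBr3 (5 equiv), CH2Cl2, −78 °C → rt; MeOH/H2O quench
Reagents that add atoms: none
Why: BBr3 cleaves both aryl methyl ethers (the 2-OMe is activated by chelation to the CHO), freeing the two oxygens that become C6=O and C8=O.

**Step 4**
Reactants: **6** 2-iodo-4,6-dihydroxy-5-methylbenzaldehyde; **7** trimethylsilylacetylene
Product: **8** 4,6-dihydroxy-5-methyl-2-[(trimethylsilyl)ethynyl]benzaldehyde
Conditions: Pd(PPh3)2Cl2 (3 mol%), CuI (5 mol%), Et3N, THF, rt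
Reagents that add atoms: TMS-acetylene, C#C[Si](C)(C)C (**7**)
Why: Sonogashira coupling, which tolerates free phenols and the aldehyde.

**Step 5**
Reactants: **8** 4,6-dihydroxy-5-methyl-2-[(trimethylsilyl)ethynyl]benzaldehyde
Product: **9** 2-ethynyl-4,6-dihydroxy-5-methylbenzaldehyde
Conditions: K2CO3 (0.3 equiv), MeOH/THF, 0 °C, 30 min
Reagents that add atoms: none
Why: Mild base-mediated C(sp)–Si protodesilylation.

**Step 6**
Reactants: **10** (E)-3-iodoacrylic acid; **11** 2-(trimethylsilyl)ethanol
Product: **12** 2-(trimethylsilyl)ethyl (E)-3-iodoacrylate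
Conditions: EDC·HCl, DMAP (cat.), CH2Cl2, 0 °C → rt
Reagents that add atoms: none
Why: Steglich esterification; the TMSE ester is later removed by fluoride together with the silyl ethers, and the E-alkene geometry is already fixed.

**Step 7**
Reactants: **9** 2-ethynyl-4,6-dihydroxy-5-methylbenzaldehyde; **12** TMSE (E)-3-iodoacrylate
Product: **13** TMSE (E)-5-(2-formyl-3,5-dihydroxy-4-methylphenyl)pent-2-en-4-ynoate
Conditions: Pd(PPh3)4 (5 mol%), CuI (10 mol%), Et3N, THF, rt, dark
Reagents that add atoms: none
Why: Sonogashira coupling of a vinyl iodide with a terminal alkyne proceeds with retention of the E-alkene.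

**Step 8**
Reactants: **13** TMSE (E)-5-(2-formyl-3,5-dihydroxy-4-methylphenyl)pent-2-en-4-ynoate
Product: **14** TMSE (E)-3-(7-methyl-6,8-dioxo-7H-isochromen-3-yl)acrylate (7-deoxy azaphilone, diketo tautomer)
Conditions: AgOTf (5 mol%), CH2Cl2, rt, 1 h, dark; filter through Celite and concentrate; use immediately
Reagents that add atoms: none
Why: π-Acid-catalysed 6-endo attack of the aldehyde oxygen on the alkyne gives the 2-benzopyrylium, and protodemetalation and loss of a phenol proton give the neutral azaphilone (a Porco-type cycloisomerisation), which has no stereocentre yet.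

**Step 9**
Reactants: **15** 2-iodoresorcinol; **16** enantiopure ethyl lactate
Product: **17** C2-symmetric diethyl 2,2′-[(2-iodo-1,3-phenylene)bis(oxy)]dipropanoate
Conditions: PPh3 (2.6 equiv), DIAD (2.6 equiv), THF, 0 °C → rt, 16 h
Reagents that add atoms: ethyl lactate, second equivalent, CC(O)C(=O)OCC (**16**)
Why: Double Mitsunobu etherification of the phenols proceeds with inversion at the lactate carbinol carbon, converting the lactate into the aryloxypropanoate of opposite configuration, so the C2-symmetric iodoarene is formed with both stereocentres set.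

**Step 10**
Reactants: **18** orsellinic acid; **19** tert-butyldimethylsilyl chloride
Product: **20** 2,4-bis(tert-butyldimethylsilyloxy)-6-methylbenzoic acid
Conditions: TBSCl (3.5 equiv), imidazole (8 equiv), DMF, rt, 16 h; then THF/H2O/AcOH workup to hydrolyse the silyl ester
Reagents that add atoms: TBSCl, CC(C)(C)[Si](C)(C)Cl (**19**)
Why: Per-silylation followed by selective hydrolysis of the labile silyl ester leaves the aryl TBS ethers intact.

**Step 11**
Reactants: **17** C2-symmetric diethyl 2,2′-[(2-iodo-1,3-phenylene)bis(oxy)]dipropanoate; **20** 2,4-bis-TBS-6-methylbenzoic acid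
Product: **21** chiral bis(aroyloxy)-λ³-iodane, Ar*I(O2CAr′)2
Conditions: (i) AcOOH (32% in AcOH, 1.2 equiv), CH2Cl2, rt, 1 h; (ii) **20** (2.4 equiv in total), CH2Cl2, rt, 1 h; concentrate three times from CH2Cl2 to remove AcOH; use crude
Reagents that add atoms: second equivalent of **20**, Cc1cc(O[Si](C)(C)C(C)(C)C)cc(O[Si](C)(C)C(C)(C)C)c1C(=O)O (peracetic acid, CC(=O)OO, is only the oxidant and leaves no atoms in the product)
Why: Peracid oxidation gives Ar*I(OAc)2, and ligand exchange with two equivalents of acid **20** (AcOH driven off) gives a preformed reagent, which avoids competing carboxylate byproducts such as m-chlorobenzoate (net: 17 + 2 × 20 + AcOOH → 21 + AcOH + H2O).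

**Step 12 (key step)**
Reactants: **14** TMSE (E)-3-(7-methyl-6,8-dioxo-7H-isochromen-3-yl)acrylate; **21** chiral bis(aroyloxy)iodane of the sense that gives 7R
Product: **22** TMSE (E)-3-[(7R)-7-(2,4-bis-TBSO-6-methylbenzoyloxy)-7-methyl-6,8-dioxo-7H-isochromen-3-yl]acrylate
Conditions: **21** (1.5 equiv), CH2Cl2, 4 Å MS, −40 → 0 °C, 12 h, dark
Reagents that add atoms: none (co-products are iodoarene **17**, recovered, and acid **20**)
Why: Proposed new method: the enolised 7-deoxy azaphilone (a 2-methyl-1,3-dione/benzopyrylium-phenolate) is doubly activated at C7 and binds the I(III) centre, and the neighbouring aroyloxy ligand is then delivered to C7 by inner-sphere ligand coupling or SN2′ on the face shielded by the C2-symmetric lactate arms, setting the (R) quaternary centre and the ester together; the closest known reactions are chiral-iodane enantioselective oxidative dearomatisation of naphthols and PIDA α-acyloxylation of 1,3-dicarbonyls (and racemic PIDA 7-acetoxylation of azaphilones).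

**Step 13**
Reactants: **22** protected mitorubrinic acid
Product: **23** mitorubrinic acid
Conditions: TBAF (1 M in THF, 6 equiv), THF, 0 °C, 20 min; quench with AcOH/aq. NH4Cl, acidify to pH ~3; purify by RP-HPLC
Reagents that add atoms: none
Why: Fluoride removes both aryl TBS ethers and the TMSE ester (fluoride-induced β-elimination to ethylene and TMSF) in one operation, and the quaternary C7 centre cannot epimerise.

## Compound list

| No. | Name | SMILES | Role |
|---|---|---|---|
| 1 | 2,4-dihydroxy-3-methylbenzaldehyde | Cc1c(O)ccc(C=O)c1O | starting material |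
| 2 | iodomethane | CI | starting material |
| 3 | 2,4-dimethoxy-3-methylbenzaldehyde | Cc1c(OC)ccc(C=O)c1OC | intermediate |
| 4 | iodine | II | starting material |
| 5 | 2-iodo-4,6-dimethoxy-5-methylbenzaldehyde | O=Cc1c(I)cc(OC)c(C)c1OC | intermediate |
| 6 | 2-iodo-4,6-dihydroxy-5-methylbenzaldehyde | O=Cc1c(I)cc(O)c(C)c1O | intermediate |
| 7 | trimethylsilylacetylene | C#C[Si](C)(C)C | starting material |
| 8 | 4,6-dihydroxy-5-methyl-2-(TMS-ethynyl)benzaldehyde | O=Cc1c(C#C[Si](C)(C)C)cc(O)c(C)c1O | intermediate |
| 9 | 2-ethynyl-4,6-dihydroxy-5-methylbenzaldehyde | O=Cc1c(C#C)cc(O)c(C)c1O | intermediate |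
| 10 | (E)-3-iodoacrylic acid | OC(=O)/C=C/I | starting material |
| 11 | 2-(trimethylsilyl)ethanol | C[Si](C)(C)CCO | starting material |
| 12 | TMSE (E)-3-iodoacrylate | C[Si](C)(C)CCOC(=O)/C=C/I | intermediate |
| 13 | TMSE (E)-5-(2-formyl-3,5-dihydroxy-4-methylphenyl)pent-2-en-4-ynoate | O=Cc1c(C#C/C=C/C(=O)OCC[Si](C)(C)C)cc(O)c(C)c1O | intermediate |
| 14 | 7-deoxy azaphilone TMSE ester | CC1C(=O)C=C2C=C(/C=C/C(=O)OCC[Si](C)(C)C)OC=C2C1=O | intermediate |
| 15 | 2-iodoresorcinol | Oc1cccc(O)c1I | starting material |
| 16 | ethyl lactate (one enantiomer; the structures do not show the hand of 16, 17 or 21) | CC(O)C(=O)OCC | starting material |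
| 17 | C2-symmetric lactate-derived 2-iodoresorcinol diether (chiral iodoarene) | CCOC(=O)C(C)Oc1cccc(OC(C)C(=O)OCC)c1I | intermediate (chiral reagent precursor, recovered after Step 12) |
| 18 | orsellinic acid | Cc1cc(O)cc(O)c1C(=O)O | starting material |
| 19 | tert-butyldimethylsilyl chloride | CC(C)(C)[Si](C)(C)Cl | starting material |
| 20 | 2,4-bis(TBSO)-6-methylbenzoic acid | Cc1cc(O[Si](C)(C)C(C)(C)C)cc(O[Si](C)(C)C(C)(C)C)c1C(=O)O | intermediate |
| 21 | chiral bis(aroyloxy)-λ³-iodane | CCOC(=O)C(C)Oc1cccc(OC(C)C(=O)OCC)c1I(OC(=O)c1c(C)cc(O[Si](C)(C)C(C)(C)C)cc1O[Si](C)(C)C(C)(C)C)OC(=O)c1c(C)cc(O[Si](C)(C)C(C)(C)C)cc1O[Si](C)(C)C(C)(C)C | intermediate (reagent) |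
| 22 | protected mitorubrinic acid | Cc1cc(O[Si](C)(C)C(C)(C)C)cc(O[Si](C)(C)C(C)(C)C)c1C(=O)O[C@]1(C)C(=O)C=C2C=C(/C=C/C(=O)OCC[Si](C)(C)C)OC=C2C1=O | intermediate |
| 23 | mitorubrinic acid | Cc1cc(O)cc(O)c1C(=O)O[C@]1(C)C(=O)C=C2C=C(/C=C/C(=O)O)OC=C2C1=O | target |

## Totals

- Total steps: 13, including Step 6 (ester side branch), Steps 9–11 (reagent branch: iodoarene, silylated acid, iodane) and the main chain.
- Longest linear sequence: 9 steps (Steps 1, 2, 3, 4, 5, 7, 8, 12, 13).

## Three steps most likely to fail

1. **Step 12, enantioselective dearomative acyloxylation.**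
   - Risks: low ee, attack at C5 instead of C7, or arene oxidation of the silylated orsellinate.
   - Fallback: Porco-type Cu(II)/sparteine/O2 enantioselective hydroxylation of **14** to the 7-hydroxy azaphilone, using the sparteine enantiomer that gives 7R. Then acylate the tertiary alcohol with the acid chloride of **20** (DMAP). This splits the key step into hydroxylation and esterification.
2. **Step 8, 6-endo cycloisomerisation of the electron-poor enynoate.**
   - Risk: 5-exo closure to an isobenzofuran competes because the δ-carbon is electrophilic.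
   - Fallback: make the alkyne as Ar–C≡C–CH(OEt)2 instead. Cyclise to the 3-(diethoxymethyl) azaphilone, unmask the 3-formyl group, and build the (E)-acrylate afterwards by Horner–Wadsworth–Emmons olefination. This builds the side chain after the pyran is closed.
3. **Step 13, global fluoride deprotection of a base-sensitive azaphilone.**
   - Risks: basic TBAF may cleave the activated tertiary ester, add to the pyran, or leave the TMSE ester unremoved.
   - Fallback: redesign the protecting groups. Use a bis-MOM orsellinate and a tert-butyl acrylate, then remove both in a single cold TFA or ZnBr2 acidolysis.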